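At early times in the dusk run crystals stayed within the scatter; they stood clear of it at 20.0 h, with 4.0%, and I looked for the line at which they appear.

| setting | dusk | winter | flask |
|---|---|---|---|
| free monomer | 0.020 M | 0.030 M | 0.020 M |
| initiator | 0.20 mM | 0.20 mM | 0.20 mM |
| remark | the very flask that is asked about, followed so far | run made earlier |  |
| time |  |  | 2.0 d |

| run | time / h | monomer in chains / % | crystals / % | free monomer / % |
|---|---|---|---|---|
| dusk | 1.33 | 1.5 | 0 | 91.0 |
| dusk | 4.00 | 6.6 | 0 | 71.9 |
| dusk | 6.00 | 12.4 | 0.3 | 58.8 |
| dusk | 10.0 | 19.0 | 0.2 | 41.1 |
| dusk | 15.0 | 27.7 | 0 | 27.5 |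
| dusk | 20.0 | 33.1 | 4.0 | 20.2 |
| winter | 1.33 | 1.7 | 0.1 | 90.3 |
| winter | 4.00 | 9.0 | 0.3 | 69.9 |
| winter | 6.00 | 14.1 | 0.9 | 56.7 |
| winter | 10.0 | 24.1 | 3.8 | 38.1 |
| winter | 15.0 | 31.3 | 11.9 | 26.2 |
| winter | 20.0 | 36.1 | 16.5 | 18.4 |

(readings scatter by 0.5 percentage points)

- what is said of monomer in chains includes crystals
- crystals is a solid; its amount is given per volume of the solution

1. how much monomer in chains and crystals together there is at 2.0 d, in percent of the free monomer charged
2. concentration of monomer in chains in solution at 2.0 d, in percent of saturation

From the last winter reading, monomer in chains less crystals taken on the winter charge, I read 5.88 mM as the saturation concentration (the solubility), the [monomer in chains] that solution holds beside crystals. The last dusk reading, from another charge, gave 5.82 mM. I made the winter value the zero of my scale: whatever monomer in chains lies above it I counted as crystals. For the flask the zero lay at 29.4% of the charge, and the dusk run already stood above it with 33.1% at 20.0 h, rising at each reading, so for 2.0 d I committed to crystals standing in a saturated solution.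

The forecast gave 46% (40% to 56%) and 100% (93% to 106%): “With crystals present at 2 d, the solution should sit at saturation”.

The flask gave 49.8% and 100%. On my scale that was 20 percentage points above zero, and the flask held 20.7% of crystals.

    crystals ⇌ monomer in chains, rate k1*(cs1 - [monomer in chains]) while solid is left; crystals form when [monomer in chains] > cs1 (solubility = 5.80 mM, k = 6.40 h⁻¹)
    free monomer + initiator → living end + monomer in chains (k = 15.0 M⁻¹ h⁻¹)
    free monomer ⇌ dormant form (K = 2.90, k = 0.0660 h⁻¹)
    initiator → spent initiator (k = 0.00980 h⁻¹)
    free monomer + living end → monomer in chains + living end, rate k5*[living end]*[free monomer] (k = 260 M⁻¹ h⁻¹)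

The flask had not come to rest at 2.0 d. Its dissolved monomer in chains was steady, made and used at a ratio of 0.998, but 9.08% of the charge was still free monomer and 41.1% dormant form. Left until 20.0 d, ten times as long, the flask came down to 0.210% of the charge as free monomer and 0.981% as dormant form, while monomer in chains, crystals counted, rose to 98.8%. My scale put that 69 points above zero, and the crystals stood at 69.8%.

Readings and results stem from a simulated flask from invented constants, noise included.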